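**Retrosynthetic overview**

1. The target is the methyl (−)-shikimate core (3R,4S,5R) carrying 3-OAc and 4,5-bis[(R)-2-methylbutanoate]. The acyl groups go on last, with O3 told apart from O4/O5 through a cyclic 3,4-orthoacetate.
2. Key disconnection: C2–C3 and C4–C5 together, by a Diels–Alder reaction of methyl 3-furoate (C2, C1 with its ester, C6, C5 and O5) with vinylene carbonate (C3, C4 and their cis oxygens).
3. Enabling feature: C2 (vinylic CH) and C5 (CH–O) stand 1,4 across the cyclohexene and flank the cis-3,4-diol, with O5 trans to O4. Letting O5 also bond to C2 turns the ring into an endo 7-oxanorbornene, which is a furan adduct.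
4. The extra C2–O bond of this temporary oxygen bridge is β to the C1 ester. Conjugate hydride addition at C6 followed by β-elimination cuts it, places the double bond at C1=C2 and frees O5–H.
5. Ring order: oxygen-bridged bicycle (carbocycle plus temporary bridge, dioxolanone carried along), then the monocyclic cyclohexene. The Diels–Alder adduct is racemic, so absolute configuration comes from a lipase resolution at C5, which caps throughput at half.

Key step: step 1

Remark: (R)-2-methylbutanoic acid of high enantiomeric purity is taken as a commercial starting material; both acyl stereocenters of the target read as (R) and the ring as (3R,4S,5R), the natural shikimate series.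

**Route**

Step 1
Reactants: 1 methyl furan-3-carboxylate (methyl 3-furoate); 2 vinylene carbonate (1,3-dioxol-2-one)
Product: 3 racemic endo cycloadduct methyl (1R*,2S*,6R*,7S*)-4-oxo-3,5,10-trioxatricyclo[5.2.1.0^2,6]dec-8-ene-8-carboxylate
Conditions: 2 (3 equiv), BHT (cat.), CH2Cl2, 13 kbar, 50 °C; exo isomer removed by chromatography or crystallization
Reagents that add atoms: none
Why: A concerted, suprafacial [4+2] cycloaddition (Diels–Alder reaction) joins the furan diene (C2=C1–C6=C5 of the target, with the ring oxygen spanning C2 and C5) to the cis-enediol carbonate (C3=C4), forming C2–C3 and C4–C5 in one transition state; the closest known reaction is the cycloaddition of furan itself with vinylene carbonate to the 7-oxanorbornene carbonate, and pressure is the established remedy for deactivated furans. The carbocyclic six-membered ring is closed by this intermolecular cycloaddition, and because the diene is cyclic the same event makes the oxygen-bridged bicyclo[2.2.1] frame, while the dioxolanone ring is carried in unchanged. C3 and C4 come out cis because the ring-locked (Z)-alkene adds suprafacially. C5 and the temporary center C2 are set relative to them by the endo approach, in which the carbonate lies under the diene and ends anti to the oxygen bridge, which is the 4,5-trans relation of the target. The step needs endo selectivity and must not revert: the compact endo transition state should be favored under pressure and the moderate temperature should suppress cycloreversion to the thermodynamically preferred exo adduct, while regiochemistry is no issue because the dienophile is symmetric. The adduct is racemic; the absolute configuration is fixed in step 3.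

Step 2
Reactants: 3 racemic endo cycloadduct
Product: 6 racemic methyl 3,4-O-carbonylshikimate, via copper enolate 4 (not isolated), via copper alkoxide 5 (not isolated)
Conditions: [(Ph3P)CuH]6 (0.2 equiv of hexamer, 1.2 equiv hydride), toluene/THF, 0 °C to rt; then sat. aq NH4Cl
Reagents that add atoms: none
Why: Conjugate reduction by copper hydride followed by E1cB β-alkoxide elimination: hydride should add to C6, the β-carbon of the strained bicyclic enoate, and the resulting monovalent copper enolate 4 carries the bridge C2–O bond in the β-position, so that elimination, driven by release of the strain of the oxygen-bridged bicycle, opens the bridge to the C5 alkoxide 5 and moves the double bond to C1=C2 (the same enolate-triggered bridge opening that amide bases effect on 7-oxanorbornane-2-carboxylates and that hydride donors effect on 7-oxanorbornenyl sulfones), while the cyclic carbonate is inert to this soft hydride and no new stereocenter arises because C6 becomes a methylene and C2 becomes trigonal.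

Step 3
Reactants: 6 racemic methyl 3,4-O-carbonylshikimate
Product: 7 methyl (3R,4S,5R)-5-O-acetyl-3,4-O-carbonylshikimate
Conditions: immobilized Burkholderia cepacia lipase, vinyl acetate (3 equiv), MTBE, 30 °C, stopped near 45% conversion; chromatography
Reagents that add atoms: vinyl acetate, C=COC(C)=O
Why: Lipase-catalysed kinetic resolution by irreversible transesterification, in which the empirical size rule for lipases and secondary alcohols (oxygenated C4 as the large group, the C6 methylene as the medium group) predicts that the (5R) alcohol is acetylated faster, so that the (3R,4S,5R) enantiomer should be converted to 7 while the (3S,4R,5S) alcohol stays behind and is removed; this fixes the absolute configuration of C3, C4 and C5 without making a new stereocenter.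

Step 4
Reactants: 7 methyl (3R,4S,5R)-5-O-acetyl-3,4-O-carbonylshikimate
Product: 8 methyl shikimate, methyl (3R,4S,5R)-3,4,5-trihydroxycyclohex-1-ene-1-carboxylate
Conditions: K2CO3 (0.2 equiv), MeOH, 0 °C to rt; neutralized with acidic ion-exchange resin
Reagents that add atoms: none
Why: Base-catalysed transesterification with methanol should cleave the secondary acetate and the cyclic carbonate (which leaves as dimethyl carbonate) while exchange at the conjugated methyl ester is degenerate, and no stereocenter is touched.

Step 5
Reactants: 8 methyl shikimate
Product: 10 methyl 3-O-acetylshikimate, via cyclic orthoacetate 9 (not isolated)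
Conditions: MeC(OMe)3 (1.2 equiv), camphorsulfonic acid (0.05 equiv), CH2Cl2/MeCN, rt; then 80% aq AcOH, rt
Reagents that add atoms: trimethyl orthoacetate, COC(C)(OC)OC; water, O
Why: Acid-catalysed orthoester exchange should engage only the cis-3,4-diol in a five-membered cyclic orthoacetate (the trans-4,5-diol cannot span it without strain), and mild aqueous acid hydrolysis of cyclic orthoesters of cis-diols on six-membered rings is known to open through the 1,3-dioxolan-2-ylium ion to the ester on the axial oxygen, here the pseudoaxial allylic O3, leaving O4 and O5 free with no stereocenter formed or touched.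

Step 6
Reactants: 10 methyl 3-O-acetylshikimate; 11 (R)-2-methylbutanoic acid
Product: 12 methyl (3R,4S,5R)-3-acetoxy-4,5-bis{[(2R)-2-methylbutanoyl]oxy}cyclohex-1-ene-1-carboxylate (target)
Conditions: 11 (3 equiv), DCC (3 equiv), DMAP (0.2 equiv), CH2Cl2, 0 °C to rt
Reagents that add atoms: none
Why: Steglich esterification (carbodiimide with DMAP) acylates both remaining equatorial hydroxyls, and excess activated acid at low temperature with only catalytic DMAP should outrun acetyl migration from O3 to O4 and should not epimerize the α-stereocenter of the acid, which carries no activating α-substituent; no ring stereocenter is touched.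

**Compound list**

1 | methyl furan-3-carboxylate (methyl 3-furoate) | COC(=O)c1ccoc1 | starting material
2 | vinylene carbonate (1,3-dioxol-2-one) | O=C1OC=CO1 | starting material
3 | racemic methyl (1R*,2S*,6R*,7S*)-4-oxo-3,5,10-trioxatricyclo[5.2.1.0^2,6]dec-8-ene-8-carboxylate; endo adduct, carbonate anti to the oxygen bridge, ester on C8 next to bridgehead C7; SMILES shows the enantiomer that is carried on | COC(=O)C1=C[C@H]2O[C@@H]1[C@H]3OC(=O)O[C@@H]23 | intermediate
4 | monovalent copper enolate of the saturated bicyclic ester (O-bound, phosphine ligands omitted; racemic) | COC(O[Cu])=C1C[C@H]2O[C@@H]1[C@H]3OC(=O)O[C@@H]23 | intermediate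
5 | monovalent copper 5-alkoxide of methyl 3,4-O-carbonylshikimate (phosphine ligands omitted; racemic) | COC(=O)C1=C[C@H]2OC(=O)O[C@H]2[C@H](O[Cu])C1 | intermediate
6 | racemic methyl 3,4-O-carbonylshikimate, methyl (3aR*,7R*,7aS*)-7-hydroxy-2-oxo-3a,6,7,7a-tetrahydro-1,3-benzodioxole-5-carboxylate; SMILES shows the (3R,4S,5R) enantiomer in shikimate numbering | COC(=O)C1=C[C@H]2OC(=O)O[C@H]2[C@H](O)C1 | intermediate
7 | methyl (3R,4S,5R)-5-O-acetyl-3,4-O-carbonylshikimate | COC(=O)C1=C[C@H]2OC(=O)O[C@H]2[C@H](OC(C)=O)C1 | intermediate
8 | methyl shikimate, methyl (3R,4S,5R)-3,4,5-trihydroxycyclohex-1-ene-1-carboxylate | COC(=O)C1=C[C@@H](O)[C@@H](O)[C@H](O)C1 | intermediate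
9 | methyl 3,4-O-(1-methoxyethylidene)shikimate, cyclic orthoacetate of the cis-3,4-diol (both epimers at the orthoester carbon) | COC(=O)C1=C[C@H]2OC(C)(OC)O[C@H]2[C@H](O)C1 | intermediate
10 | methyl 3-O-acetylshikimate, methyl (3R,4S,5R)-3-acetoxy-4,5-dihydroxycyclohex-1-ene-1-carboxylate | COC(=O)C1=C[C@@H](OC(C)=O)[C@@H](O)[C@H](O)C1 | intermediate
11 | (R)-2-methylbutanoic acid | CC[C@@H](C)C(=O)O | starting material
12 | methyl (3R,4S,5R)-3-acetoxy-4,5-bis{[(2R)-2-methylbutanoyl]oxy}cyclohex-1-ene-1-carboxylate | CC[C@@H](C)C(=O)O[C@@H]1[C@H](OC(C)=O)C=C(C(=O)OC)C[C@H]1OC(=O)[C@H](C)CC | target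

**Step count and risks**

Total step count: 6. Longest linear sequence: 6 steps (1 or 2 to 12).

Steps most likely to fail:

Step 1. The ester-deactivated furan may react too slowly with the weak dienophile, the adduct may revert, or endo/exo selectivity may be poor. The fallback sets out from 2 and comes back at 6. It moves the ester carbon out of the cycloaddition: 2 is heated with furan (neat, sealed tube, 125 °C) in the known cycloaddition, and separation gives the meso endo adduct 3,5,10-trioxatricyclo[5.2.1.0^2,6]dec-8-en-4-one F1. Hydromethoxycarbonylation of its strained alkene (PdCl2(PPh3)2, TsOH cat., CO 20 bar, MeOH/toluene, 60 °C) should give racemic methyl exo-4-oxo-3,5,10-trioxatricyclo[5.2.1.0^2,6]decane-8-carboxylate F2. KN(SiMe3)2 in THF at −78 °C then opens the oxygen bridge by E1cB elimination to racemic 6.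

Step 2. The copper enolate may be protonated before it eliminates, stopping at the saturated ester, or the product enoate may be reduced further. The fallback sets out from 3 and comes back at 6. It separates reduction from bridge opening: hydrogenation of 3 from the exo face (H2, Pd/C, EtOAc, rt) should give racemic methyl endo-4-oxo-3,5,10-trioxatricyclo[5.2.1.0^2,6]decane-8-carboxylate F3, and KN(SiMe3)2 in THF at −78 °C effects the known enolate β-elimination to 6.

Step 3. The lipase may discriminate the enantiomers insufficiently, leaving optical purity incomplete; if its sense is opposite to the prediction, the recovered alcohol instead of the acetate enters step 4 with the same chemistry. The fallback sets out from 6 and comes back at 8. It replaces the enzymatic resolution by covalent diastereomers: 6 is acylated with (1S)-camphanic chloride (pyridine, DMAP, CH2Cl2). Methyl (3R,4S,5R)-5-O-[(1S)-camphanoyl]-3,4-O-carbonylshikimate F4 is separated by crystallization or chromatography from methyl (3S,4R,5S)-5-O-[(1S)-camphanoyl]-3,4-O-carbonylshikimate F5. Methanolysis of F4 (K2CO3, MeOH) removes camphanate and carbonate to give 8.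

Further compounds
F1 | step 1 | meso endo 3,5,10-trioxatricyclo[5.2.1.0^2,6]dec-8-en-4-one | C1=C[C@H]2O[C@@H]1[C@H]3OC(=O)O[C@@H]23
F2 | step 1 | racemic methyl exo-4-oxo-3,5,10-trioxatricyclo[5.2.1.0^2,6]decane-8-carboxylate | COC(=O)[C@H]1C[C@H]2O[C@@H]1[C@H]3OC(=O)O[C@@H]23
F3 | step 2 | racemic methyl endo-4-oxo-3,5,10-trioxatricyclo[5.2.1.0^2,6]decane-8-carboxylate | COC(=O)[C@@H]1C[C@H]2O[C@@H]1[C@H]3OC(=O)O[C@@H]23
F4 | step 3 | methyl (3R,4S,5R)-5-O-[(1S)-camphanoyl]-3,4-O-carbonylshikimate | COC(=O)C1=C[C@H]2OC(=O)O[C@H]2[C@H](OC(=O)[C@@]34CC[C@@](C)(C(=O)O3)C4(C)C)C1
F5 | step 3 | methyl (3S,4R,5S)-5-O-[(1S)-camphanoyl]-3,4-O-carbonylshikimate | COC(=O)C1=C[C@@H]2OC(=O)O[C@@H]2[C@@H](OC(=O)[C@@]34CC[C@@](C)(C(=O)O3)C4(C)C)C1
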